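Target read from the SMILES: epicatechin-(4β→6)-epicatechin-(4β→8)-epicatechin-(4β→6)-epicatechin (units 1 to 4 from the top). All four units are (2R,3R) and every C4 substituent is trans to the neighbouring 3-OH, so the molecule is two identical (4β→6) dimers joined 4β→8.
Cuts: in unit 2, C4–C4a and C4–C8(unit 3) together (C4 returns to an acetal carbon), then O1–C2 (to a phenol and a cis-epoxide), then C4(unit 1)–C6(unit 2) (to a 4-alkoxyflavan and a phloroglucinol ether). Unit 4 is cut the same way, with hydride in place of unit 3.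
Enabling feature: C4 of unit 2 is a methine bonded to two phloroglucinol-type carbons (C4a of its own ring A and C8 of ring A of unit 3), i.e. an aldehyde carbon arylated twice. O1 of unit 2 lies para to C6, so in the open precursor the two carbons ortho to O1 are equivalent and closure can only give the 4→6 connectivity.
Forward: epicatechin → 4-activated monomer → 4β-aryl phenol → one ether acetal that serves both halves. Hydride-terminated closure of ring C of unit 4 gives the lower dimer. The bromine-capped ether acetal plus the lower dimer then closes ring C of unit 2 last and arylates it in the same flask, followed by global hydrogenolysis.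
Stereochemistry: C2/C3 of units 1 and 3 come from (−)-epicatechin. C2/C3 of units 2 and 4 come from Jacobsen epoxidation of a Z-alkene and SN2 opening with inversion. The three C4 centres come from attack on flavan-4-yl cations anti to the 3-oxygen.
Helpers: a bulky silyl ether (regiocontrol), bromine caps at C8 of units 1, 2 and 4 (site control) and benzyl ethers. The silyl ether is cleaved in step 6; the bromine caps and benzyl ethers leave in the last step.

Key step: step 14

Remark: slow rotation about the interflavan bonds gives interconverting rotamers, so each such compound is counted once. Compounds 16 and 19 are drawn as the 3,4-trans epimers, although either C4 epimer would ionise to the same cation.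

Step 1
Reactants: 1 (−)-epicatechin
Product: 2 5,7,3',4'-tetra-O-benzyl-(−)-epicatechin
Conditions: BnBr (4.2 equiv), K2CO3, DMF, 0 °C to rt
Reagents that add atoms: benzyl bromide BrCc1ccccc1
Why: Williamson etherification in which the four acidic phenols are alkylated under carbonate conditions while the secondary 3-OH stays free and C2/C3 are untouched.

Step 2
Reactants: 2 5,7,3',4'-tetra-O-benzyl-(−)-epicatechin
Product: 3 3,5,7,3',4'-penta-O-benzyl-(−)-epicatechin
Conditions: NaH, BnBr, DMF, 0 °C to rt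
Reagents that add atoms: benzyl bromide BrCc1ccccc1
Why: Williamson etherification of the remaining alkoxide; with no free phenol left the base cannot open ring C, so C2 is not epimerised.

Step 3
Reactants: 3 3,5,7,3',4'-penta-O-benzyl-(−)-epicatechin
Product: 4 4β-(2-ethoxyethoxy)-3,5,7,3',4'-penta-O-benzylepicatechin (4-O trans to 3-O)
Conditions: DDQ, 2-ethoxyethanol, CH2Cl2, rt
Reagents that add atoms: 2-ethoxyethanol CCOCCO
Why: Benzylic oxidation in which DDQ abstracts hydride from the C4 methylene activated by the 5,7-dioxygenated ring A and the alcohol adds to the cation anti to the 3-benzyloxy group, which sets C4 as 4β.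

Step 4
Reactants: 5 3,5-bis(benzyloxy)phenol
Product: 6 [3,5-bis(benzyloxy)phenoxy]tri(propan-2-yl)silane
Conditions: TIPSCl, imidazole, DMF, rt
Reagents that add atoms: chlorotri(propan-2-yl)silane CC(C)[Si](Cl)(C(C)C)C(C)C
Why: Standard silylation of a phenol; the bulky silyl ether is the helper that shields both ring carbons ortho to it in step 5.

Step 5
Reactants: 4 4β-(2-ethoxyethoxy)-penta-O-benzylepicatechin; 6 [3,5-bis(benzyloxy)phenoxy]tri(propan-2-yl)silane
Product: 7 4β-[2,6-bis(benzyloxy)-4-(triisopropylsilyloxy)phenyl]-3,5,7,3',4'-penta-O-benzylepicatechin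
Conditions: 6 (3 equiv), TMSOTf (0.2 equiv), CH2Cl2, −78 to −40 °C
Reagents that add atoms: none
Why: Lewis-acid Friedel–Crafts coupling of a 4-alkoxyflavan with a phloroglucinol triether, in which the cation is attacked on its β face, anti to the 3-benzyloxy and C2 aryl groups (C4 set as 4β), by the one arene carbon not shielded by the silyl group, while the excess of 6 suppresses self-condensation.

Step 6
Reactants: 7 silyl ether from step 5
Product: 8 4β-[2,6-bis(benzyloxy)-4-hydroxyphenyl]-3,5,7,3',4'-penta-O-benzylepicatechin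
Conditions: TBAF, AcOH (1.1 equiv each), THF, 0 °C
Reagents that add atoms: none
Why: Fluoride cleavage of an aryl silyl ether, buffered so that all benzyl ethers and stereocentres stay untouched and only the oxygen para to the flavanyl group is set free.

Step 7
Reactants: 8 phenol from step 6
Product: 9 4β-[2,6-bis(benzyloxy)-3-bromo-4-hydroxyphenyl]-3,5,7,3',4'-penta-O-benzylepicatechin
Conditions: NBS (1.0 equiv), i-Pr2NH (10 mol %), CH2Cl2, −78 to −40 °C
Reagents that add atoms: N-bromosuccinimide O=C1CCC(=O)N1Br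
Why: Amine-catalysed ortho-bromination of a phenol; the free phenol ring is the most activated arene present, its two ortho carbons are equivalent, and the bromine later serves as the C8 cap of units 2 and 4.

Step 8
Reactants: 10 4-bromo-1,2-bis(benzyloxy)benzene; 11 3,3-diethoxyprop-1-yne
Product: 12 1,2-bis(benzyloxy)-4-(3,3-diethoxyprop-1-yn-1-yl)benzene
Conditions: Pd(PPh3)2Cl2 (3 mol %), CuI (5 mol %), Et3N, 70 °C
Reagents that add atoms: none
Why: Sonogashira coupling of an aryl bromide with a terminal alkyne, which brings in C2, C3 and C4 with C4 already at the aldehyde oxidation level.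

Step 9
Reactants: 12 aryl alkyne acetal
Product: 13 (Z)-1,2-bis(benzyloxy)-4-(3,3-diethoxyprop-1-en-1-yl)benzene
Conditions: H2 (1 atm), Pd/CaCO3 poisoned with Pb(OAc)2, quinoline, EtOAc, rt
Reagents that add atoms: none
Why: Lindlar semihydrogenation, in which syn addition of hydrogen gives the Z-alkene and the benzyl ethers survive on the poisoned catalyst.

Step 10
Reactants: 13 Z-alkene acetal
Product: 14 (2S,3S)-2-[3,4-bis(benzyloxy)phenyl]-3-(diethoxymethyl)oxirane (cis-epoxide)
Conditions: (S,S)-(salen)MnCl [salen = N,N'-bis(3,5-di-tert-butylsalicylidene)cyclohexane-1,2-diamine dianion] (5 mol %), aq NaOCl (pH 11), 4-phenylpyridine N-oxide, CH2Cl2, 0 °C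
Reagents that add atoms: sodium hypochlorite [Na+].[O-]Cl
Why: Jacobsen epoxidation of a cis-disubstituted aryl alkene, the best substrate class of this catalyst; by analogy with cis-cinnamates the (S,S)-catalyst should give the (2S,3S)-cis-epoxide, which fixes the later C3 and sets the later C2 in the configuration to be inverted.

Step 11
Reactants: 9 bromophenol; 14 cis-epoxy acetal
Product: 15 (1R,2S)-1-[3,4-bis(benzyloxy)phenyl]-3,3-diethoxy-2-hydroxypropyl ether of phenol 9 (ether acetal)
Conditions: 14 (1.3 equiv), Cs2CO3 (20 mol %), DMF, 70 °C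
Reagents that add atoms: none
Why: Base-catalysed SN2 opening of an aryl epoxide by a phenoxide at the benzylic carbon (the other carbon is shielded and deactivated by the acetal) with inversion under non-ionising conditions, which gives the threo, epicatechin-type C2/C3 relationship, while adducts of the minor epoxide enantiomer are diastereomers and can be removed here.

Step 12
Reactants: 15 ether acetal
Product: 17 3,5,7,3',4'-penta-O-benzylepicatechin-(4β→6)-(8-bromo-5,7,3',4'-tetra-O-benzylepicatechin) (lower dimer), via 4-ethoxy lower dimer 16 (not isolated)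
Conditions: Et3SiH (5 equiv), TMSOTf (0.3 equiv), CH2Cl2, −78 to −30 °C
Reagents that add atoms: none
Why: Proposed new method: acetal ionisation and 6-exo-trig Friedel–Crafts closure by the free ring-A carbon ortho to O1 give 16, whose flavan-4-yl cation is then reduced by Et3SiH; the intramolecular arylation should outrun bimolecular hydride transfer to the first oxocarbenium ion, the excess silane should outrun attack by C8 of a second molecule, C2 and C3 are not touched, and the closest known reaction types are the Lewis-acid cyclisation of 3-aryloxypropanal acetals to 4-alkoxychromans and the ionic hydrogenation of benzylic ethers and flavan-3,4-diols.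

Step 13
Reactants: 15 ether acetal
Product: 18 8-bromo derivative of 15 (bromine at C8 of the closed flavan unit)
Conditions: NBS (1.0 equiv), CH2Cl2, −40 to 0 °C
Reagents that add atoms: N-bromosuccinimide O=C1CCC(=O)N1Br
Why: Electrophilic aromatic bromination at C8 of the flavan ring A, the most nucleophilic position left because ring A of the open unit is deactivated by its own bromine, in line with the C8-selective bromination of benzylated flavan-3-ols; this bromine blocks self-condensation in step 14.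

Step 14
Reactants: 18 bromine-capped ether acetal; 17 lower dimer
Product: 20 octadeca-O-benzyl-tribromo tetramer (Br at C8 of units 1, 2 and 4; 3-OH of units 2 and 4 free), via ring-closed 4-ethoxy dimer 19 (not isolated)
Conditions: 17 (1.5 equiv), TMSOTf (0.3 equiv), 4 Å MS, CH2Cl2, −78 to −20 °C; then Et3N
Reagents that add atoms: none
Why: Proposed new method: TMSOTf ionises the acetal of 18 to an α-oxygenated oxocarbenium ion, the only free ring-A carbon ortho to O1 attacks it (6-exo-trig Friedel–Crafts cyclialkylation through a half-chair with the C2 aryl group equatorial and the 3-oxygen axial) to give 19, which is by constitution the classical 4-alkoxyflavan extension unit and is ionised in the same flask to the flavan-4-yl cation that C8 of unit 3 of 17 captures. The closest known reaction types are the twofold Friedel–Crafts arylation of acetals to 1,1-diarylalkanes, the Lewis-acid cyclisation of 3-aryloxypropanal acetals to 4-alkoxychromans and the TMSOTf-catalysed coupling of 4-(2-ethoxyethoxy)flavan-3-ols with benzylated flavan-3-ols. The only new stereocentre, C4 of unit 2, is set in the second arylation by the ring just formed: the nucleophile enters the β face, anti to the axial 3-oxygen and to the C2 aryl group, which gives the 2,3-cis-3,4-trans array as in epicatechin-derived couplings, while C2 and C3 are not touched. If 17 adds to the open oxocarbenium ion first, ionisation of the remaining ethoxy group and closure by ring A lead to the same constitution, and the peri 5-benzyloxy group again favours the quasi-axial β aryl group. Chemoselectivity is needed between the acetal and the benzylic aryl ether O1–C2 (the more basic acetal oxygen is silylated first at low temperature and the oxygen at C3 disfavours a C2 cation) and among the ring-A positions (C8 of units 1, 2 and 4 carries bromine and the C6–H positions lie between two benzyloxy groups, so C8 of unit 3 is the one reactive site).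

Step 15
Reactants: 20 protected tetramer
Product: 21 epicatechin-(4β→6)-epicatechin-(4β→8)-epicatechin-(4β→6)-epicatechin (target)
Conditions: H2 (1 atm), Pd(OH)2/C, Et3N (3.3 equiv), THF/MeOH/H2O, rt
Reagents that add atoms: none
Why: Global hydrogenolysis of eighteen benzyl ethers with hydrodebromination of three aryl bromides, in which Et3N takes up HBr so that the acid-labile interflavan bonds survive and no stereocentre is affected.

Compound list
1 | (−)-epicatechin | Oc1cc(O)c2c(c1)O[C@H](c1ccc(O)c(O)c1)[C@H](O)C2 | starting material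
2 | 5,7,3',4'-tetra-O-benzyl-(−)-epicatechin | O(Cc1ccccc1)c1cc(OCc3ccccc3)c2c(c1)O[C@H](c1ccc(OCc3ccccc3)c(OCc3ccccc3)c1)[C@H](O)C2 | intermediate
3 | 3,5,7,3',4'-penta-O-benzyl-(−)-epicatechin | O(Cc1ccccc1)c1cc(OCc3ccccc3)c2c(c1)O[C@H](c1ccc(OCc3ccccc3)c(OCc3ccccc3)c1)[C@H](OCc1ccccc1)C2 | intermediate
4 | 4β-(2-ethoxyethoxy)-3,5,7,3',4'-penta-O-benzylepicatechin | O(Cc1ccccc1)c1cc(OCc3ccccc3)c2c(c1)O[C@H](c1ccc(OCc3ccccc3)c(OCc3ccccc3)c1)[C@H](OCc1ccccc1)[C@H]2OCCOCC | intermediate
5 | 3,5-bis(benzyloxy)phenol | Oc1cc(OCc2ccccc2)cc(OCc2ccccc2)c1 | starting material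
6 | [3,5-bis(benzyloxy)phenoxy]tri(propan-2-yl)silane | CC(C)[Si](C(C)C)(C(C)C)Oc1cc(OCc2ccccc2)cc(OCc2ccccc2)c1 | intermediate
7 | 4β-[2,6-bis(benzyloxy)-4-(triisopropylsilyloxy)phenyl]-penta-O-benzylepicatechin | O(Cc1ccccc1)c1cc(OCc3ccccc3)c2c(c1)O[C@H](c1ccc(OCc3ccccc3)c(OCc3ccccc3)c1)[C@H](OCc1ccccc1)[C@H]2c1c(OCc2ccccc2)cc(O[Si](C(C)C)(C(C)C)C(C)C)cc1OCc1ccccc1 | intermediate
8 | 4β-[2,6-bis(benzyloxy)-4-hydroxyphenyl]-penta-O-benzylepicatechin | O(Cc1ccccc1)c1cc(OCc3ccccc3)c2c(c1)O[C@H](c1ccc(OCc3ccccc3)c(OCc3ccccc3)c1)[C@H](OCc1ccccc1)[C@H]2c1c(OCc2ccccc2)cc(O)cc1OCc1ccccc1 | intermediate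
9 | 4β-[2,6-bis(benzyloxy)-3-bromo-4-hydroxyphenyl]-penta-O-benzylepicatechin | O(Cc1ccccc1)c1cc(OCc3ccccc3)c2c(c1)O[C@H](c1ccc(OCc3ccccc3)c(OCc3ccccc3)c1)[C@H](OCc1ccccc1)[C@H]2c1c(OCc2ccccc2)cc(O)c(Br)c1OCc1ccccc1 | intermediate
10 | 4-bromo-1,2-bis(benzyloxy)benzene | Brc1ccc(OCc2ccccc2)c(OCc2ccccc2)c1 | starting material
11 | 3,3-diethoxyprop-1-yne | C#CC(OCC)OCC | starting material
12 | 1,2-bis(benzyloxy)-4-(3,3-diethoxyprop-1-yn-1-yl)benzene | CCOC(OCC)C#Cc1ccc(OCc2ccccc2)c(OCc2ccccc2)c1 | intermediate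
13 | (Z)-1,2-bis(benzyloxy)-4-(3,3-diethoxyprop-1-en-1-yl)benzene | CCOC(OCC)/C=C\c1ccc(OCc2ccccc2)c(OCc2ccccc2)c1 | intermediate
14 | (2S,3S)-2-[3,4-bis(benzyloxy)phenyl]-3-(diethoxymethyl)oxirane (cis) | CCOC(OCC)[C@H]1O[C@H]1c1ccc(OCc2ccccc2)c(OCc2ccccc2)c1 | intermediate
15 | ether acetal: (1R,2S)-1-[3,4-bis(benzyloxy)phenyl]-3,3-diethoxy-2-hydroxypropyl ether of 9 | O(Cc1ccccc1)c1cc(OCc3ccccc3)c2c(c1)O[C@H](c1ccc(OCc3ccccc3)c(OCc3ccccc3)c1)[C@H](OCc1ccccc1)[C@H]2c1c(OCc2ccccc2)cc(O[C@H](c2ccc(OCc3ccccc3)c(OCc3ccccc3)c2)[C@H](O)C(OCC)OCC)c(Br)c1OCc1ccccc1 | intermediate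
16 | 4-ethoxy lower dimer (ring C of unit 4 closed, OEt at its C4, drawn 3,4-trans) | O(Cc1ccccc1)c1cc(OCc3ccccc3)c2c(c1)O[C@H](c1ccc(OCc3ccccc3)c(OCc3ccccc3)c1)[C@H](OCc1ccccc1)[C@H]2c1c(OCc2ccccc2)c(Br)c2c(c1OCc1ccccc1)[C@H](OCC)[C@@H](O)[C@@H](c1ccc(OCc3ccccc3)c(OCc3ccccc3)c1)O2 | intermediate
17 | lower dimer: penta-O-benzylepicatechin-(4β→6)-(8-bromo-5,7,3',4'-tetra-O-benzylepicatechin) | O(Cc1ccccc1)c1cc(OCc3ccccc3)c2c(c1)O[C@H](c1ccc(OCc3ccccc3)c(OCc3ccccc3)c1)[C@H](OCc1ccccc1)[C@H]2c1c(OCc2ccccc2)c(Br)c2c(c1OCc1ccccc1)C[C@@H](O)[C@@H](c1ccc(OCc3ccccc3)c(OCc3ccccc3)c1)O2 | intermediate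
18 | bromine-capped ether acetal (15 with Br at C8 of the closed flavan unit) | O(Cc1ccccc1)c1cc(OCc3ccccc3)c2c(c1Br)O[C@H](c1ccc(OCc3ccccc3)c(OCc3ccccc3)c1)[C@H](OCc1ccccc1)[C@H]2c1c(OCc2ccccc2)cc(O[C@H](c2ccc(OCc3ccccc3)c(OCc3ccccc3)c2)[C@H](O)C(OCC)OCC)c(Br)c1OCc1ccccc1 | intermediate
19 | ring-closed 4-ethoxy dimer (ring C of unit 2 closed, OEt at its C4, drawn 3,4-trans) | O(Cc1ccccc1)c1cc(OCc3ccccc3)c2c(c1Br)O[C@H](c1ccc(OCc3ccccc3)c(OCc3ccccc3)c1)[C@H](OCc1ccccc1)[C@H]2c1c(OCc2ccccc2)c(Br)c2c(c1OCc1ccccc1)[C@H](OCC)[C@@H](O)[C@@H](c1ccc(OCc3ccccc3)c(OCc3ccccc3)c1)O2 | intermediate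
20 | octadeca-O-benzyl-tribromo tetramer | O(Cc1ccccc1)c1cc(OCc3ccccc3)c2c(c1Br)O[C@H](c1ccc(OCc3ccccc3)c(OCc3ccccc3)c1)[C@H](OCc1ccccc1)[C@H]2c1c(OCc2ccccc2)c(Br)c2c(c1OCc1ccccc1)[C@H](c1c(OCc4ccccc4)cc(OCc4ccccc4)c3c1O[C@H](c1ccc(OCc4ccccc4)c(OCc4ccccc4)c1)[C@H](OCc1ccccc1)[C@H]3c1c(OCc4ccccc4)c(Br)c3c(c1OCc1ccccc1)C[C@@H](O)[C@@H](c1ccc(OCc4ccccc4)c(OCc4ccccc4)c1)O3)[C@@H](O)[C@@H](c1ccc(OCc3ccccc3)c(OCc3ccccc3)c1)O2 | intermediate
21 | epicatechin-(4β→6)-epicatechin-(4β→8)-epicatechin-(4β→6)-epicatechin | Oc1cc(O)c2c(c1)O[C@H](c1ccc(O)c(O)c1)[C@H](O)[C@H]2c1c(O)cc2c(c1O)[C@H](c1c(O)cc(O)c3c1O[C@H](c1ccc(O)c(O)c1)[C@H](O)[C@H]3c1c(O)cc3c(c1O)C[C@@H](O)[C@@H](c1ccc(O)c(O)c1)O3)[C@@H](O)[C@@H](c1ccc(O)c(O)c1)O2 | target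

Total step count: 15. Longest linear sequence: 10 steps (1, 2, 3, 5, 6, 7, 11, 12, 14, 15).

Steps most likely to fail

Step 14. The benzylic aryl ether O1–C2 may ionise before the ring has closed, or chain growth may set in when a second cation attacks the product. The fallback uses known chemistry only, sets out from 17 and comes back at 20. Bromination of 17 with NBS at C8 of its upper unit gives the doubly capped dimer F1. DDQ with 2-ethoxyethanol oxidises the only remaining C4 methylene to the 4β-(2-ethoxyethoxy) dimer F2. TMSOTf-catalysed coupling of F2 with a second portion of 17 then gives 20. In this variant ring C of unit 2 is already closed when the halves are joined.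

Step 12. Hydride may be transferred to the open oxocarbenium ion before the arene closes the ring, or the cation may be taken up by C8 of a second molecule. The fallback uses known chemistry, sets out from 9 and comes back at 17. Addition of CH2=CHMgBr to purchased 3,4-bis(benzyloxy)benzaldehyde gives the racemic allylic alcohol F3. Sharpless kinetic-resolution epoxidation (Ti(OiPr)4, L-(+)-diisopropyl tartrate, t-BuOOH) gives the erythro epoxy alcohol F4. Mitsunobu etherification of 9 with F4 (PPh3, DIAD) inverts the carbinol carbon and gives the aryl ether epoxide F5. The 6-endo epoxide–arene cyclisation known for aryl glycidyl ethers (AuCl3/AgOTf, CH2Cl2) attacks the terminal epoxide carbon and gives 17.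

Step 5. Regioselectivity between the carbon para to the silyloxy group and the two carbons ortho to it may be poor. The fallback sets out from 4 and comes back at 7. Coupling of 4 with an excess of phloroglucinol, which is symmetric and has only one kind of carbon, gives the triol F6. TIPSCl and imidazole at low temperature silylate the one hydroxyl group that is not flanked by the flavanyl substituent and give the monosilyl ether F7. Benzylation of the two hindered phenols (BnBr, K2CO3, acetone) then gives 7.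

Further compounds
F1 | step 14 | (8-bromo-penta-O-benzylepicatechin)-(4β→6)-(8-bromo-5,7,3',4'-tetra-O-benzylepicatechin) | O(Cc1ccccc1)c1cc(OCc3ccccc3)c2c(c1Br)O[C@H](c1ccc(OCc3ccccc3)c(OCc3ccccc3)c1)[C@H](OCc1ccccc1)[C@H]2c1c(OCc2ccccc2)c(Br)c2c(c1OCc1ccccc1)C[C@@H](O)[C@@H](c1ccc(OCc3ccccc3)c(OCc3ccccc3)c1)O2
F2 | step 14 | F1 with a 4β-(2-ethoxyethoxy) group at C4 of the lower unit | O(Cc1ccccc1)c1cc(OCc3ccccc3)c2c(c1Br)O[C@H](c1ccc(OCc3ccccc3)c(OCc3ccccc3)c1)[C@H](OCc1ccccc1)[C@H]2c1c(OCc2ccccc2)c(Br)c2c(c1OCc1ccccc1)[C@H](OCCOCC)[C@@H](O)[C@@H](c1ccc(OCc3ccccc3)c(OCc3ccccc3)c1)O2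
F3 | step 12 | rac-1-[3,4-bis(benzyloxy)phenyl]prop-2-en-1-ol | C=CC(O)c1ccc(OCc2ccccc2)c(OCc2ccccc2)c1
F4 | step 12 | (S)-[3,4-bis(benzyloxy)phenyl][(R)-oxiran-2-yl]methanol (erythro) | O[C@@H](c1ccc(OCc2ccccc2)c(OCc2ccccc2)c1)[C@H]1CO1
F5 | step 12 | (R)-[3,4-bis(benzyloxy)phenyl][(R)-oxiran-2-yl]methyl ether of 9 | O(Cc1ccccc1)c1cc(OCc3ccccc3)c2c(c1)O[C@H](c1ccc(OCc3ccccc3)c(OCc3ccccc3)c1)[C@H](OCc1ccccc1)[C@H]2c1c(OCc2ccccc2)cc(O[C@H](c2ccc(OCc3ccccc3)c(OCc3ccccc3)c2)[C@H]2CO2)c(Br)c1OCc1ccccc1
F6 | step 5 | 4β-(2,4,6-trihydroxyphenyl)-penta-O-benzylepicatechin | O(Cc1ccccc1)c1cc(OCc3ccccc3)c2c(c1)O[C@H](c1ccc(OCc3ccccc3)c(OCc3ccccc3)c1)[C@H](OCc1ccccc1)[C@H]2c1c(O)cc(O)cc1O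
F7 | step 5 | 4β-[2,6-dihydroxy-4-(triisopropylsilyloxy)phenyl]-penta-O-benzylepicatechin | O(Cc1ccccc1)c1cc(OCc3ccccc3)c2c(c1)O[C@H](c1ccc(OCc3ccccc3)c(OCc3ccccc3)c1)[C@H](OCc1ccccc1)[C@H]2c1c(O)cc(O[Si](C(C)C)(C(C)C)C(C)C)cc1O
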